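**Plan**

- Retrosynthesis: the two benzyl ethers are removed last; ring A is then taken two hydrogens below the arene; at that level both bonds that join the pyran ring to ring A, C4–C4a and O1–C2, are cut in one stroke, which leaves a six-carbon ring (11) and a three-carbon epoxy triflate (17).
- Enabling feature: ring A is a 5-alkylresorcinol monomethyl ether (oxygen at C7 and C8a, chain at C5). At the dihydro level it is the methyl enol ether of a 5-substituted cyclohexane-1,3-dione: its carbonyl oxygen is the future O1, its only kinetically acidic α′-carbon is the future C4a, and its enol ether is already the C7 methoxy group. C2 is benzylic to an alkoxyaryl ring, so an epoxide opens there.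
- Forward: 11 is made in four steps from 1-(benzyloxy)-3-iodobenzene (Heck, Wittig, malonate annulation, enol etherification); 17 in four steps from 4-(benzyloxy)-3,5-dimethoxybenzaldehyde (olefination, reduction, asymmetric epoxidation, triflation).
- The two are joined in one flask by α′-alkylation and 6-endo epoxide opening, a (3+3) annulation that builds the pyran ring; ring A is then aromatized with DDQ and the benzyl ethers are hydrogenolysed.
- Stereochemistry: C3 comes from the Sharpless asymmetric epoxidation of cinnamyl alcohol 15 with L-(+)-diisopropyl tartrate; C2 is set by inversion at the benzylic epoxide carbon, which gives the 2,3-trans (2R,3S) arrangement.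

Key step: step 9

Remark: chroman numbering (O1, C2, C3, C4, C4a, C5 to C8, C8a) is used for the bicyclic compounds and for the atoms that become them; 11 is racemic at C5, so 19 and 20 are mixtures of ring epimers that converge when ring A is aromatized in step 10.

**Route**

Step 1
Reactants: 1 1-(benzyloxy)-3-iodobenzene; 2 prop-2-en-1-ol (allyl alcohol)
Product: 3 3-[3-(benzyloxy)phenyl]propanal
Conditions: Pd(OAc)2 (cat.), n-Bu4NCl, NaHCO3, DMF, 45 °C
Reagents that add atoms: none
Why: Heck arylation of allyl alcohol under ligand-free phase-transfer conditions, in which the aryl group adds to the terminal alkene carbon and β-hydride elimination toward the carbinol carbon gives an enol that tautomerizes to the saturated aldehyde.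

Step 2
Reactants: 3 3-[3-(benzyloxy)phenyl]propanal; 4 1-(triphenylphosphoranylidene)propan-2-one
Product: 5 (E)-6-[3-(benzyloxy)phenyl]hex-3-en-2-one
Conditions: CH2Cl2, reflux
Reagents that add atoms: none
Why: Wittig olefination with a stabilized keto ylide, which should give the (E)-enone from an unbranched aldehyde.

Step 3
Reactants: 5 (E)-6-[3-(benzyloxy)phenyl]hex-3-en-2-one; 6 dimethyl malonate
Product: 10 5-{2-[3-(benzyloxy)phenyl]ethyl}cyclohexane-1,3-dione, via Michael adduct 7 (not isolated), via cyclic keto ester 8 (not isolated), via keto acid 9 (not isolated)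
Conditions: NaOMe, MeOH, reflux; then 2 M aq NaOH, reflux; then 2 M HCl to pH 2, 80 °C
Reagents that add atoms: none
Why: Michael addition of sodiomalonate to the enone, Claisen (Dieckmann-type) closure of the methyl ketone onto one ester, saponification and decarboxylation of the β-keto acid form the classical route to 5-substituted cyclohexane-1,3-diones, and the aryl benzyl ether is stable to the base and to dilute acid.

Step 4
Reactants: 10 5-{2-[3-(benzyloxy)phenyl]ethyl}cyclohexane-1,3-dione
Product: 11 5-{2-[3-(benzyloxy)phenyl]ethyl}-3-methoxycyclohex-2-en-1-one (racemic)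
Conditions: MeOH, p-TsOH·H2O (cat.), 3 Å molecular sieves, reflux
Reagents that add atoms: methanol, CO
Why: acid-catalysed enol etherification of a cyclic 1,3-dione; the dione is symmetric, so only one (racemic) vinylogous ester can form.

Step 5
Reactants: 12 4-(benzyloxy)-3,5-dimethoxybenzaldehyde; 13 triethyl phosphonoacetate
Product: 14 ethyl (E)-3-[4-(benzyloxy)-3,5-dimethoxyphenyl]prop-2-enoate
Conditions: NaH, THF, 0 °C to rt
Reagents that add atoms: none
Why: Horner–Wadsworth–Emmons olefination of an aromatic aldehyde, which should give the (E)-cinnamate.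

Step 6
Reactants: 14 ethyl (E)-3-[4-(benzyloxy)-3,5-dimethoxyphenyl]prop-2-enoate
Product: 15 (E)-3-[4-(benzyloxy)-3,5-dimethoxyphenyl]prop-2-en-1-ol
Conditions: iBu2AlH (2.2 equiv), CH2Cl2, −78 °C; aq potassium sodium tartrate work-up
Reagents that add atoms: none
Why: 1,2-reduction of a conjugated ester to the allylic alcohol by iBu2AlH at low temperature, which leaves the alkene and the benzyl ether untouched.

Step 7
Reactants: 15 (E)-3-[4-(benzyloxy)-3,5-dimethoxyphenyl]prop-2-en-1-ol
Product: 16 {(2S,3S)-3-[4-(benzyloxy)-3,5-dimethoxyphenyl]oxiran-2-yl}methanol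
Conditions: Ti(OiPr)4 (10 mol %), L-(+)-diisopropyl tartrate (12 mol %), t-BuOOH, 4 Å molecular sieves, CH2Cl2, −20 °C
Reagents that add atoms: tert-butyl hydroperoxide, CC(C)(C)OO
Why: Sharpless asymmetric epoxidation of an (E)-allylic alcohol, in which L-(+)-tartrate directs oxygen to the face that gives the (2S,3S)-epoxy alcohol, as with (E)-cinnamyl alcohol, and so fixes the future C3 configuration and, after inversion, that of C2.

Step 8
Reactants: 16 {(2S,3S)-3-[4-(benzyloxy)-3,5-dimethoxyphenyl]oxiran-2-yl}methanol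
Product: 17 {(2S,3S)-3-[4-(benzyloxy)-3,5-dimethoxyphenyl]oxiran-2-yl}methyl trifluoromethanesulfonate
Conditions: Tf2O, 2,6-lutidine, CH2Cl2, −78 °C; cold aq NaHCO3 wash, used at once as a cold solution
Reagents that add atoms: trifluoromethanesulfonic anhydride, O=S(=O)(OS(=O)(=O)C(F)(F)F)C(F)(F)F
Why: sulfonylation of a primary alcohol with Tf2O and a hindered pyridine base at −78 °C, which does not touch the epoxide stereocentres and gives an electrophile reactive enough for a ketone enolate at low temperature.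

Step 9
Reactants: 11 5-{2-[3-(benzyloxy)phenyl]ethyl}-3-methoxycyclohex-2-en-1-one; 17 {(2S,3S)-3-[4-(benzyloxy)-3,5-dimethoxyphenyl]oxiran-2-yl}methyl trifluoromethanesulfonate
Product: 20 (2R,3S)-2-[4-(benzyloxy)-3,5-dimethoxyphenyl]-5-{2-[3-(benzyloxy)phenyl]ethyl}-7-methoxy-3,4,5,6-tetrahydro-2H-chromen-3-ol (mixture of C5 epimers), via lithium dienolate 18 (not isolated), via epoxy ketone 19 (not isolated)
Conditions: LiN(iPr)2 (LDA, 1.05 equiv), THF, −78 °C; 17 in THF, −78 to −40 °C; then BF3·OEt2 (3 equiv), −78 to −20 °C; Et3N, then aq NaHCO3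
Reagents that add atoms: none
Why: Proposed new method: LDA deprotonates vinylogous ester 11 only at the α′-carbon (the future C4a, next to the carbon that carries the arylethyl chain), and lithium dienolate 18 displaces the primary triflate of 17 by SN2 to make the C4–C4a bond in 19; BF3 then activates the aryl epoxide, the vinylogous-ester carbonyl oxygen opens it at the benzylic carbon to make the O1–C2 bond, and the resulting 1,3-dialkoxyallyl cation loses the C4a proton to give dienol ether 20. The closest known reaction types are the Stork–Danheiser α′-alkylation of 3-alkoxycyclohexenones with reactive primary electrophiles and the acid-promoted 6-endo opening of aryl- or vinyl-activated epoxides by an internal oxygen nucleophile, including the closure of epoxy ketones to cyclic ketals through the carbonyl oxygen; their union in one flask as a (3+3) annulation on a vinylogous-ester α′-enolate is without precedent. The pyran ring closes in the 6-endo-tet mode at the epoxide, preferred over 5-exo attack at C3 because only C2, benzylic to the 4-alkoxy-3,5-dimethoxyphenyl ring, can carry positive charge in the transition state. C3 keeps the configuration set in step 7 because its C–O bond is never broken, and C2 is set by inversion in the anti opening; should the opening become SN1-like, the fixed C3 centre still directs closure to the diequatorial 2,3-trans product, so either pathway should give (2R,3S). The step needs C- over O-alkylation (lithium counter-ion in THF without polar additives), attack at the CH2OTf carbon and not at the epoxide (the triflate is far more reactive at −78 °C), and regiocontrol on ring A, which the substrate secures because the future C4a is the only kinetically acidic carbon of 11 and the methoxy group already sits at the future C7. The ring stereocentres at C4a and C5 in 19 and at C5 in 20 are of no consequence because ring A is aromatized in step 10.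

Step 10
Reactants: 20 (2R,3S)-2-[4-(benzyloxy)-3,5-dimethoxyphenyl]-5-{2-[3-(benzyloxy)phenyl]ethyl}-7-methoxy-3,4,5,6-tetrahydro-2H-chromen-3-ol
Product: 21 (2R,3S)-2-[4-(benzyloxy)-3,5-dimethoxyphenyl]-5-{2-[3-(benzyloxy)phenyl]ethyl}-7-methoxy-3,4-dihydro-2H-chromen-3-ol
Conditions: DDQ (1.0 equiv), solid NaHCO3, CH2Cl2, −20 to 0 °C
Reagents that add atoms: none
Why: quinone dehydrogenation of a 1,3-dioxygenated cyclohexa-1,3-diene, in which hydride abstraction from C6 gives an oxygen-stabilized cyclohexadienyl cation that loses the C5 proton, so aromatization should be far faster than oxidation of the benzyl ethers or of the chroman C4–H, and C2 and C3 are not touched.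

Step 11
Reactants: 21 (2R,3S)-2-[4-(benzyloxy)-3,5-dimethoxyphenyl]-5-{2-[3-(benzyloxy)phenyl]ethyl}-7-methoxy-3,4-dihydro-2H-chromen-3-ol
Product: 22 (2R,3S)-2-(4-hydroxy-3,5-dimethoxyphenyl)-5-[2-(3-hydroxyphenyl)ethyl]-7-methoxy-3,4-dihydro-2H-chromen-3-ol
Conditions: H2 (1 atm), Pd(OH)2 on carbon, EtOAc/MeOH, rt
Reagents that add atoms: none
Why: hydrogenolysis of the two aryl benzyl ethers under mild conditions, as is usual for benzylated flavan-3-ols, under which the cyclic benzylic C2–O1 bond and both stereocentres should survive.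

**Compound list**

1 | 1-(benzyloxy)-3-iodobenzene | Ic1cccc(OCc2ccccc2)c1 | starting material
2 | prop-2-en-1-ol (allyl alcohol) | C=CCO | starting material
3 | 3-[3-(benzyloxy)phenyl]propanal | O=CCCc1cccc(OCc2ccccc2)c1 | intermediate
4 | 1-(triphenylphosphoranylidene)propan-2-one | CC(=O)C=P(c1ccccc1)(c1ccccc1)c1ccccc1 | starting material
5 | (E)-6-[3-(benzyloxy)phenyl]hex-3-en-2-one | CC(=O)/C=C/CCc1cccc(OCc2ccccc2)c1 | intermediate
6 | dimethyl malonate | COC(=O)CC(=O)OC | starting material
7 | dimethyl 2-{1-[3-(benzyloxy)phenyl]-5-oxohexan-3-yl}propanedioate (Michael adduct) | CC(=O)CC(CCc1cccc(OCc2ccccc2)c1)C(C(=O)OC)C(=O)OC | intermediate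
8 | methyl 2-{2-[3-(benzyloxy)phenyl]ethyl}-4,6-dioxocyclohexane-1-carboxylate (formed as its sodium enolate) | COC(=O)C1C(CCc2cccc(OCc3ccccc3)c2)CC(=O)CC1=O | intermediate
9 | 2-{2-[3-(benzyloxy)phenyl]ethyl}-4,6-dioxocyclohexane-1-carboxylic acid | OC(=O)C1C(CCc2cccc(OCc3ccccc3)c2)CC(=O)CC1=O | intermediate
10 | 5-{2-[3-(benzyloxy)phenyl]ethyl}cyclohexane-1,3-dione | O=C1CC(CCc2cccc(OCc3ccccc3)c2)CC(=O)C1 | intermediate
11 | 5-{2-[3-(benzyloxy)phenyl]ethyl}-3-methoxycyclohex-2-en-1-one (racemic) | COC1=CC(=O)CC(CCc2cccc(OCc3ccccc3)c2)C1 | intermediate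
12 | 4-(benzyloxy)-3,5-dimethoxybenzaldehyde | COc1cc(C=O)cc(OC)c1OCc1ccccc1 | starting material
13 | triethyl phosphonoacetate | CCOC(=O)CP(=O)(OCC)OCC | starting material
14 | ethyl (E)-3-[4-(benzyloxy)-3,5-dimethoxyphenyl]prop-2-enoate | CCOC(=O)/C=C/c1cc(OC)c(OCc2ccccc2)c(OC)c1 | intermediate
15 | (E)-3-[4-(benzyloxy)-3,5-dimethoxyphenyl]prop-2-en-1-ol | OC/C=C/c1cc(OC)c(OCc2ccccc2)c(OC)c1 | intermediate
16 | {(2S,3S)-3-[4-(benzyloxy)-3,5-dimethoxyphenyl]oxiran-2-yl}methanol | OC[C@@H]1O[C@H]1c1cc(OC)c(OCc2ccccc2)c(OC)c1 | intermediate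
17 | {(2S,3S)-3-[4-(benzyloxy)-3,5-dimethoxyphenyl]oxiran-2-yl}methyl trifluoromethanesulfonate | O=S(=O)(OC[C@@H]1O[C@H]1c1cc(OC)c(OCc2ccccc2)c(OC)c1)C(F)(F)F | intermediate
18 | lithium 3-{2-[3-(benzyloxy)phenyl]ethyl}-5-methoxycyclohexa-1,5-dien-1-olate (α′-dienolate of 11) | [Li+].[O-]C1=CC(CCc2cccc(OCc3ccccc3)c2)CC(OC)=C1 | intermediate
19 | 5-{2-[3-(benzyloxy)phenyl]ethyl}-6-({(2S,3S)-3-[4-(benzyloxy)-3,5-dimethoxyphenyl]oxiran-2-yl}methyl)-3-methoxycyclohex-2-en-1-one (ring epimers) | COC1=CC(=O)C(C[C@@H]2O[C@H]2c2cc(OC)c(OCc3ccccc3)c(OC)c2)C(CCc2cccc(OCc3ccccc3)c2)C1 | intermediate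
20 | (2R,3S)-2-[4-(benzyloxy)-3,5-dimethoxyphenyl]-5-{2-[3-(benzyloxy)phenyl]ethyl}-7-methoxy-3,4,5,6-tetrahydro-2H-chromen-3-ol (double bonds C4a=C8a and C7=C8; C5 epimers) | COC1=CC2=C(C(CCc3cccc(OCc4ccccc4)c3)C1)C[C@H](O)[C@@H](c1cc(OC)c(OCc3ccccc3)c(OC)c1)O2 | intermediate
21 | (2R,3S)-2-[4-(benzyloxy)-3,5-dimethoxyphenyl]-5-{2-[3-(benzyloxy)phenyl]ethyl}-7-methoxy-3,4-dihydro-2H-chromen-3-ol | COc1cc(CCc2cccc(OCc3ccccc3)c2)c2c(c1)O[C@H](c1cc(OC)c(OCc3ccccc3)c(OC)c1)[C@@H](O)C2 | intermediate
22 | (2R,3S)-2-(4-hydroxy-3,5-dimethoxyphenyl)-5-[2-(3-hydroxyphenyl)ethyl]-7-methoxy-3,4-dihydro-2H-chromen-3-ol (2,3-trans) | COc1cc(CCc2cccc(O)c2)c2c(c1)O[C@H](c1cc(OC)c(O)c(OC)c1)[C@@H](O)C2 | target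

**Step count and risks**

Total step count: 11. Longest linear sequence: 7 steps (steps 1 to 4, then 9, 10 and 11; the branch through steps 5 to 8 is equally long).

Steps most likely to fail:

1. Step 9 (Proposed new method). The carbonyl oxygen may open the epoxide at C3 in the 5-exo mode, the C3 alkoxide may trap the cation as a bridged ketal, or the aryl epoxide may rearrange by hydride shift before the ring closes. Fallback: the two bonds are made in separate known reactions and the pyran ring is closed on a phenol. It sets out from 11 and 17. The alkylation stage alone (LDA, THF, −78 °C, NaHCO3 quench) should give epoxy ketone 19, now isolated. LDA with TMSCl present at −78 °C should then give [(3-{2-[3-(benzyloxy)phenyl]ethyl}-2-({(2S,3S)-3-[4-(benzyloxy)-3,5-dimethoxyphenyl]oxiran-2-yl}methyl)-5-methoxycyclohexa-1,5-dien-1-yl)oxy]trimethylsilane F1. Saegusa–Ito dehydrogenation with Pd(OAc)2 in MeCN and tautomerization of the dienone should give 3-{2-[3-(benzyloxy)phenyl]ethyl}-2-({(2S,3S)-3-[4-(benzyloxy)-3,5-dimethoxyphenyl]oxiran-2-yl}methyl)-5-methoxyphenol F2. Pyridinium p-toluenesulfonate (cat.) in CH2Cl2 at 0 °C then closes the ring by the known acid-catalysed 6-endo opening of an aryl epoxide by an ortho phenol, with inversion at C2, and the fallback comes back to the route at 21.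

2. Step 8. The primary triflate beside an electron-rich aryl epoxide may ionise at the benzylic carbon or decompose during sulfonylation or before it meets the enolate. Fallback: the epoxide is introduced after the C–C bond. It sets out from 15 and 11. PBr3 in Et2O at 0 °C should give 2-(benzyloxy)-5-[(E)-3-bromoprop-1-en-1-yl]-1,3-dimethoxybenzene F3. Stork–Danheiser alkylation of the lithium dienolate of 11 (LDA, THF, −78 °C) should give 5-{2-[3-(benzyloxy)phenyl]ethyl}-6-{(E)-3-[4-(benzyloxy)-3,5-dimethoxyphenyl]prop-2-en-1-yl}-3-methoxycyclohex-2-en-1-one F4. Shi epoxidation with the enantiomer of the D-fructose-derived ketone (made from L-sorbose), KHSO5 and K2CO3 at about pH 10.5 in MeCN/dimethoxymethane at 0 °C should epoxidize the trans-styrenyl alkene in preference to the push–pull enol ether alkene. The fallback comes back to the route at 19, which is cyclized with BF3·OEt2 as in the second stage of step 9.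

3. Step 10. DDQ may go on to abstract hydride from C4 or C2 of the electron-rich chroman once it has formed (over-oxidation), or the acidic hydroquinone may hydrolyse the dienol ether before it is oxidized. Fallback: the hydrolysis is made deliberate and ring A is aromatized from the enone level. It sets out from 20. Oxalic acid in wet THF should give (2R,3S)-2-[4-(benzyloxy)-3,5-dimethoxyphenyl]-5-{2-[3-(benzyloxy)phenyl]ethyl}-3-hydroxy-2,3,4,4a,5,6-hexahydro-7H-chromen-7-one F5. LDA (2.2 equiv) and TMSCl at −78 °C should give {[(2R,3S)-2-[4-(benzyloxy)-3,5-dimethoxyphenyl]-5-{2-[3-(benzyloxy)phenyl]ethyl}-3,4,4a,5-tetrahydro-2H-chromene-3,7-diyl]bis(oxy)}bis(trimethylsilane) F6. Saegusa–Ito dehydrogenation with Pd(OAc)2 in MeCN, tautomerization and loss of the 3-O-silyl group on work-up should give (2R,3S)-2-[4-(benzyloxy)-3,5-dimethoxyphenyl]-5-{2-[3-(benzyloxy)phenyl]ethyl}-3,4-dihydro-2H-chromene-3,7-diol F7. MeI and K2CO3 in acetone should methylate only the phenol, and the fallback comes back to the route at 21.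

**Further compounds**

F1 | step 9 | [(3-{2-[3-(benzyloxy)phenyl]ethyl}-2-({(2S,3S)-3-[4-(benzyloxy)-3,5-dimethoxyphenyl]oxiran-2-yl}methyl)-5-methoxycyclohexa-1,5-dien-1-yl)oxy]trimethylsilane | COC1=CC(O[Si](C)(C)C)=C(C[C@@H]2O[C@H]2c2cc(OC)c(OCc3ccccc3)c(OC)c2)C(CCc2cccc(OCc3ccccc3)c2)C1
F2 | step 9 | 3-{2-[3-(benzyloxy)phenyl]ethyl}-2-({(2S,3S)-3-[4-(benzyloxy)-3,5-dimethoxyphenyl]oxiran-2-yl}methyl)-5-methoxyphenol | COc1cc(O)c(C[C@@H]2O[C@H]2c2cc(OC)c(OCc3ccccc3)c(OC)c2)c(CCc2cccc(OCc3ccccc3)c2)c1
F3 | step 8 | 2-(benzyloxy)-5-[(E)-3-bromoprop-1-en-1-yl]-1,3-dimethoxybenzene | BrC/C=C/c1cc(OC)c(OCc2ccccc2)c(OC)c1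
F4 | step 8 | 5-{2-[3-(benzyloxy)phenyl]ethyl}-6-{(E)-3-[4-(benzyloxy)-3,5-dimethoxyphenyl]prop-2-en-1-yl}-3-methoxycyclohex-2-en-1-one | COC1=CC(=O)C(C/C=C/c2cc(OC)c(OCc3ccccc3)c(OC)c2)C(CCc2cccc(OCc3ccccc3)c2)C1
F5 | step 10 | (2R,3S)-2-[4-(benzyloxy)-3,5-dimethoxyphenyl]-5-{2-[3-(benzyloxy)phenyl]ethyl}-3-hydroxy-2,3,4,4a,5,6-hexahydro-7H-chromen-7-one | O=C1C=C2O[C@H](c3cc(OC)c(OCc4ccccc4)c(OC)c3)[C@@H](O)CC2C(CCc2cccc(OCc3ccccc3)c2)C1
F6 | step 10 | {[(2R,3S)-2-[4-(benzyloxy)-3,5-dimethoxyphenyl]-5-{2-[3-(benzyloxy)phenyl]ethyl}-3,4,4a,5-tetrahydro-2H-chromene-3,7-diyl]bis(oxy)}bis(trimethylsilane) | C[Si](C)(C)OC1=CC(CCc2cccc(OCc3ccccc3)c2)C2C[C@H](O[Si](C)(C)C)[C@@H](c3cc(OC)c(OCc4ccccc4)c(OC)c3)OC2=C1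
F7 | step 10 | (2R,3S)-2-[4-(benzyloxy)-3,5-dimethoxyphenyl]-5-{2-[3-(benzyloxy)phenyl]ethyl}-3,4-dihydro-2H-chromene-3,7-diol | Oc1cc(CCc2cccc(OCc3ccccc3)c2)c2c(c1)O[C@H](c1cc(OC)c(OCc3ccccc3)c(OC)c1)[C@@H](O)C2
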